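**Retrosynthetic overview**
- The target is disconnected at C2–Cl to the (2S,3R)-2,3-epoxide of the 6,8-dihydroxy-2-methyl-3-alkyl-1,4-naphthoquinone (SN2 chloride opening at C2 with inversion gives Cl and OH trans). The epoxide comes from the quinone by asymmetric nucleophilic epoxidation, and the quinone from the 1,4-dimethoxynaphthalene.
- The strategy rests on ring A (C4a, C5–C8, C8a): its oxygens sit at C6 and C8, meta to one another, with C8–OH peri to the C1 carbonyl and CH at C5 and C7. This is the pattern an arylketene plus a silyloxyalkyne delivers, forming C4a–C5, C5–C6, C7–C8 and C8–C8a.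
- The aryl diazoketone comes from 3-bromo-2,5-dimethoxy-4-methylbenzaldehyde (bromine placed ortho to a temporarily free phenol) by copper-catalysed Grignard allylation with the C15 allylic bromide, which is made from geranyl bromide and ethyl 3-methylbut-2-enoate.
- Ring order: ring B is bought as the benzene ring of the aldehyde, ring A is built in step 12, and the oxirane is closed in step 15 and opened in step 17.

Key step: step 12

Conventions: R = (4E)-5,9-dimethyl-2-(propan-2-ylidene)deca-4,8-dien-1-yl, i.e. CH2–C(=CMe2)–CH2–CH=C(Me)–CH2CH2–CH=CMe2. Naphthalene positions are numbered as in the target (C1 carbonyl next to C2, C8 peri to C1).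
Assumption: (triisopropylsilyloxy)acetylene, the alkyne partner of the key step, is used as an available reagent (a known silyl ynol ether, made by O-silylation of lithium ethynolate), and its preparation is not counted as a step.

**Route**

Step 1
Reactants: 1 ethyl 3-methylbut-2-enoate; 2 geranyl bromide
Product: 4 ethyl (4E)-5,9-dimethyl-2-(prop-1-en-2-yl)deca-4,8-dienoate (racemic), via lithium dienolate 3 (not isolated)
Conditions: LiN(iPr)2, THF/DMPU, −78 °C; then 2, −78 → 0 °C
Reagents that add atoms: none
Why: The kinetic lithium dienolate of the ester is alkylated at its α carbon by SN2 displacement on the primary allylic bromide (dienolate α-alkylation); the new α stereocentre is racemic and is removed in step 2.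

Step 2
Reactants: 4 ethyl (4E)-5,9-dimethyl-2-(prop-1-en-2-yl)deca-4,8-dienoate
Product: 5 ethyl (4E)-5,9-dimethyl-2-(propan-2-ylidene)deca-4,8-dienoate
Conditions: NaOEt (0.3 equiv), EtOH, 60 °C
Reagents that add atoms: none
Why: Base-catalysed equilibration through the same dienolate moves the terminal double bond into conjugation, the tetrasubstituted enoate being the expected thermodynamic isomer (alkene isomerisation).

Step 3
Reactants: 5 ethyl (4E)-5,9-dimethyl-2-(propan-2-ylidene)deca-4,8-dienoate
Product: 6 (4E)-5,9-dimethyl-2-(propan-2-ylidene)deca-4,8-dien-1-ol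
Conditions: iBu2AlH (2.2 equiv), CH2Cl2, −78 → 0 °C; aq. Rochelle salt
Reagents that add atoms: none
Why: Diisobutylaluminium hydride reduces the unsaturated ester 1,2 to the allylic alcohol and leaves the isolated alkenes alone (ester reduction).

Step 4
Reactants: 6 (4E)-5,9-dimethyl-2-(propan-2-ylidene)deca-4,8-dien-1-ol
Product: 7 (5E)-3-(bromomethyl)-2,6,10-trimethylundeca-2,5,9-triene
Conditions: CBr4, PPh3, CH2Cl2, 0 °C; used without storage
Reagents that add atoms: carbon tetrabromide BrC(Br)(Br)Br
Why: The Appel reaction converts the primary allylic alcohol into the bromide under neutral conditions, and the primary bromide is favoured over the transposed tertiary isomer.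

Step 5
Reactants: 8 2,5-dimethoxy-4-methylbenzaldehyde
Product: 9 2-hydroxy-5-methoxy-4-methylbenzaldehyde
Conditions: BCl3 (1.1 equiv), CH2Cl2, −78 → 0 °C; H2O
Reagents that add atoms: none
Why: BCl3 chelates the aldehyde oxygen and the ortho methoxy oxygen, so only that methyl ether is cleaved (chelation-directed ether cleavage).

Step 6
Reactants: 9 2-hydroxy-5-methoxy-4-methylbenzaldehyde
Product: 10 3-bromo-2-hydroxy-5-methoxy-4-methylbenzaldehyde
Conditions: Br2 (1.05 equiv), NaOAc, AcOH, 20 °C
Reagents that add atoms: bromine BrBr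
Why: Electrophilic aromatic bromination is directed by the free phenol, whose para position is blocked by the methoxy group, so bromine enters the one open ortho position C3.

Step 7
Reactants: 10 3-bromo-2-hydroxy-5-methoxy-4-methylbenzaldehyde
Product: 11 3-bromo-2,5-dimethoxy-4-methylbenzaldehyde
Conditions: MeI, K2CO3, DMF, 40 °C
Reagents that add atoms: iodomethane CI
Why: Williamson O-methylation of the phenoxide restores the dimethyl ether of ring B.

Step 8
Reactants: 11 3-bromo-2,5-dimethoxy-4-methylbenzaldehyde
Product: 12 3-bromo-2,5-dimethoxy-4-methylbenzaldehyde dimethyl acetal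
Conditions: HC(OMe)3, MeOH, TsOH·H2O (cat.), 50 °C; Et3N quench
Reagents that add atoms: trimethyl orthoformate COC(OC)OC; methanol CO
Why: Acid-catalysed acetalisation, driven by the orthoformate, masks the aldehyde against the Grignard reagent of step 9.

Step 9
Reactants: 12 3-bromo-2,5-dimethoxy-4-methylbenzaldehyde dimethyl acetal; 7 (5E)-3-(bromomethyl)-2,6,10-trimethylundeca-2,5,9-triene
Product: 15 3-R-2,5-dimethoxy-4-methylbenzaldehyde, via aryl Grignard reagent 13 (not isolated), via coupled dimethyl acetal 14 (not isolated)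
Conditions: Mg, LiCl, THF, 25 °C; cannulate onto 7, Li2CuCl4 (5 mol %), THF, −20 → 25 °C; then 10% aq. (CO2H)2, THF, 25 °C
Reagents that add atoms: water O
Why: Magnesium insertion gives the aryl Grignard reagent, and its copper-catalysed coupling with the allylic bromide should go at the primary carbon (SN2) because the γ carbon is fully substituted; dilute acid then hydrolyses the acetal.

Step 10
Reactants: 15 3-R-2,5-dimethoxy-4-methylbenzaldehyde
Product: 16 3-R-2,5-dimethoxy-4-methylbenzoic acid
Conditions: NaClO2, NaH2PO4, 2-methylbut-2-ene (excess), t-BuOH/THF/H2O, 0 → 20 °C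
Reagents that add atoms: sodium chlorite [Na+].[O-]Cl=O
Why: Pinnick oxidation takes the aldehyde to the acid, with 2-methylbut-2-ene trapping hypochlorous acid before it reaches the side-chain alkenes or the arene.

Step 11
Reactants: 16 3-R-2,5-dimethoxy-4-methylbenzoic acid
Product: 18 2-diazo-1-(3-R-2,5-dimethoxy-4-methylphenyl)ethan-1-one, via acid chloride 17 (not isolated)
Conditions: Me2C=C(Cl)NMe2 (1.05 equiv), CH2Cl2, 0 → 20 °C; then CH2N2 (3 equiv), Et2O, 0 °C
Reagents that add atoms: diazomethane C=[N+]=[N-]
Why: The α-chloroenamine forms the acid chloride without free HCl, so the alkenes are not hydrochlorinated, and acylation of excess diazomethane gives the α-diazoketone (first stage of the Arndt–Eistert sequence).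

Step 12
Reactants: 18 2-diazo-1-(3-R-2,5-dimethoxy-4-methylphenyl)ethan-1-one; 19 (triisopropylsilyloxy)acetylene
Product: 24 1,4-dimethoxy-2-methyl-3-R-6-(triisopropylsilyloxy)naphthalen-8-ol, via arylketene 20 (not isolated), via siloxycyclobutenone 21 (not isolated), via dienylketene 22 (not isolated), via cyclohexadienone 23 (not isolated)
Conditions: 19 (2.5 equiv), hν (medium-pressure Hg lamp, Pyrex filter), degassed ClCH2CH2Cl, 25 °C; then 80 °C in the dark
Reagents that add atoms: none
Why: Light expels N2 from 18 and the aryl carbon (future C4a) shifts to the diazo carbon (future C5) in a Wolff rearrangement to arylketene 20; the nucleophilic CH terminus of ynol ether 19 adds to the ketene carbonyl carbon and the [2+2] cycloaddition closes to the 4-aryl-3-siloxycyclobutenone 21 (C7–C8 and C5–C6 formed). Four-electron conrotatory opening of 21 (by light or heat) gives dienylketene 22, whose ketene carbon closes onto the free ortho CH of the arene by six-electron disrotatory electrocyclisation (C8–C8a, closing ring A as a six-membered carbocycle), and a proton shift in dienone 23 aromatises ring A to 24. The closest known reaction type is the Danheiser benzannulation in its diazoketone variant with trialkylsilyloxyalkynes, which gives resorcinol monosilyl ethers from aryl and heteroaryl diazoketones. No stereocentre survives, because the sp3 carbons of 21 and 23 become planar on aromatisation. The step needs regiocontrol, supplied by the polarity of 19 (its oxygen-bearing carbon can only become C6 and the ketene carbonyl carbon C8, peri to C1) and by the arene (the other ortho carbon carries OMe, so only closure at the CH position can aromatise). It also needs chemoselectivity against the three side-chain alkenes, which the much more ketenophilic ynol ether in excess and the meta placement of the chain (out of reach of the carbene and ketene carbons) should secure.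

Step 13
Reactants: 24 1,4-dimethoxy-2-methyl-3-R-6-(triisopropylsilyloxy)naphthalen-8-ol
Product: 25 1,4-dimethoxy-2-methyl-3-R-6,8-bis(triisopropylsilyloxy)naphthalene
Conditions: iPr3SiOTf (1.3 equiv), 2,6-lutidine, CH2Cl2, 0 → 25 °C
Reagents that add atoms: triisopropylsilyl triflate CC(C)[Si](OS(=O)(=O)C(F)(F)F)(C(C)C)C(C)C
Why: Silylation of the peri phenol with the silyl triflate protects ring A from oxidation in step 14 and prevents a phenoxide from deactivating the quinone in step 15.

Step 14
Reactants: 25 1,4-dimethoxy-2-methyl-3-R-6,8-bis(triisopropylsilyloxy)naphthalene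
Product: 26 2-methyl-3-R-6,8-bis(triisopropylsilyloxy)naphthalene-1,4-dione
Conditions: (NH4)2Ce(NO3)6 (2.5 equiv), MeCN/H2O, 0 °C, short reaction time
Reagents that add atoms: water O
Why: Oxidative demethylation by ceric ammonium nitrate acts on ring B, the only ring with para-disposed oxygens, and is known to tolerate prenyl-type chains in menaquinone-type substrates.

Step 15
Reactants: 26 2-methyl-3-R-6,8-bis(triisopropylsilyloxy)naphthalene-1,4-dione
Product: 27 (2S,3R)-2,3-epoxy-2-methyl-3-R-6,8-bis(triisopropylsilyloxy)-2,3-dihydronaphthalene-1,4-dione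
Conditions: t-BuOOH (3 equiv), aq. NaOH (0.5 equiv), toluene, N-(9-anthracenylmethyl)cinchoninium or -cinchonidinium bromide (10 mol %, the pseudoenantiomer that gives the drawn configuration), 0 °C, dark
Reagents that add atoms: tert-butyl hydroperoxide CC(C)(C)OO
Why: In this Weitz–Scheffer epoxidation under chiral phase-transfer catalysis the peroxide anion, ion-paired with the cinchona ammonium cation, adds to one enantiotopic face of C2=C3 and the enolate closes on the same face, so C2 and C3 are set together by the catalyst (the first run shows which of the two salts has the required facial sense).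

Step 16
Reactants: 27 (2S,3R)-2,3-epoxy-2-methyl-3-R-6,8-bis(triisopropylsilyloxy)-2,3-dihydronaphthalene-1,4-dione
Product: 28 (2S,3R)-2,3-epoxy-6,8-dihydroxy-2-methyl-3-R-2,3-dihydronaphthalene-1,4-dione
Conditions: Bu4NF (2.2 equiv), AcOH (2.5 equiv), THF, 0 °C
Reagents that add atoms: none
Why: Fluoride cleaves both aryl silyl ethers (desilylation), and acetic acid buffers the phenoxides so the epoxy diketone is not exposed to base.

Step 17
Reactants: 28 (2S,3R)-2,3-epoxy-6,8-dihydroxy-2-methyl-3-R-2,3-dihydronaphthalene-1,4-dione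
Product: 29 (2R,3S)-2-chloro-3,6,8-trihydroxy-2-methyl-3-R-2,3-dihydronaphthalene-1,4-dione (target CNP0351608.1)
Conditions: LiCl (10 equiv), AcOH (5 equiv), THF, 25 → 40 °C
Reagents that add atoms: lithium chloride [Li+].[Cl-]
Why: Acid-assisted SN2 opening of the α,β-epoxy ketone by chloride (halohydrin formation) should occur at C2, which is α to the C1 carbonyl activated by the C8–OH hydrogen bond and is the less hindered oxirane carbon (methyl against the branched side-chain CH2); attack anti to the oxirane oxygen inverts C2 to R, while C3 keeps its C–O bond (S by CIP in the product), giving Cl and OH trans.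

**Compound list**
1 | ethyl 3-methylbut-2-enoate | CCOC(=O)C=C(C)C | starting material
2 | geranyl bromide | CC(C)=CCC/C(C)=C/CBr | starting material
3 | lithium dienolate of 1 | C=C(C)C=C(OCC)O[Li] | intermediate (not isolated)
4 | ethyl (4E)-5,9-dimethyl-2-(prop-1-en-2-yl)deca-4,8-dienoate (racemic) | CC(C)=CCC/C(C)=C/CC(C(=O)OCC)C(C)=C | intermediate
5 | ethyl (4E)-5,9-dimethyl-2-(propan-2-ylidene)deca-4,8-dienoate | CC(C)=CCC/C(C)=C/CC(C(=O)OCC)=C(C)C | intermediate
6 | (4E)-5,9-dimethyl-2-(propan-2-ylidene)deca-4,8-dien-1-ol | CC(C)=CCC/C(C)=C/CC(CO)=C(C)C | intermediate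
7 | (5E)-3-(bromomethyl)-2,6,10-trimethylundeca-2,5,9-triene | CC(C)=CCC/C(C)=C/CC(CBr)=C(C)C | intermediate
8 | 2,5-dimethoxy-4-methylbenzaldehyde | COc1cc(C=O)c(OC)cc1C | starting material
9 | 2-hydroxy-5-methoxy-4-methylbenzaldehyde | COc1cc(C=O)c(O)cc1C | intermediate
10 | 3-bromo-2-hydroxy-5-methoxy-4-methylbenzaldehyde | COc1cc(C=O)c(O)c(Br)c1C | intermediate
11 | 3-bromo-2,5-dimethoxy-4-methylbenzaldehyde | COc1cc(C=O)c(OC)c(Br)c1C | intermediate
12 | 3-bromo-2,5-dimethoxy-4-methylbenzaldehyde dimethyl acetal | COc1cc(C(OC)OC)c(OC)c(Br)c1C | intermediate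
13 | [3-(dimethoxymethyl)-2,5-dimethoxy-6-methylphenyl]magnesium bromide | COc1cc(C(OC)OC)c(OC)c([Mg]Br)c1C | intermediate (not isolated)
14 | 3-R-2,5-dimethoxy-4-methylbenzaldehyde dimethyl acetal | CC(C)=CCC/C(C)=C/CC(Cc1c(C)c(OC)cc(C(OC)OC)c1OC)=C(C)C | intermediate (not isolated)
15 | 3-R-2,5-dimethoxy-4-methylbenzaldehyde | CC(C)=CCC/C(C)=C/CC(Cc1c(C)c(OC)cc(C=O)c1OC)=C(C)C | intermediate
16 | 3-R-2,5-dimethoxy-4-methylbenzoic acid | CC(C)=CCC/C(C)=C/CC(Cc1c(C)c(OC)cc(C(=O)O)c1OC)=C(C)C | intermediate
17 | 3-R-2,5-dimethoxy-4-methylbenzoyl chloride | CC(C)=CCC/C(C)=C/CC(Cc1c(C)c(OC)cc(C(=O)Cl)c1OC)=C(C)C | intermediate (not isolated)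
18 | 2-diazo-1-(3-R-2,5-dimethoxy-4-methylphenyl)ethan-1-one | CC(C)=CCC/C(C)=C/CC(Cc1c(C)c(OC)cc(C(=O)C=[N+]=[N-])c1OC)=C(C)C | intermediate
19 | (triisopropylsilyloxy)acetylene | C#CO[Si](C(C)C)(C(C)C)C(C)C | starting material
20 | (3-R-2,5-dimethoxy-4-methylphenyl)ketene | CC(C)=CCC/C(C)=C/CC(Cc1c(C)c(OC)cc(C=C=O)c1OC)=C(C)C | intermediate (not isolated)
21 | 4-(3-R-2,5-dimethoxy-4-methylphenyl)-3-(triisopropylsilyloxy)cyclobut-2-en-1-one (racemic) | CC(C)=CCC/C(C)=C/CC(Cc1c(C)c(OC)cc(C2C(=O)C=C2O[Si](C(C)C)(C(C)C)C(C)C)c1OC)=C(C)C | intermediate (not isolated)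
22 | 4-(3-R-2,5-dimethoxy-4-methylphenyl)-3-(triisopropylsilyloxy)buta-1,3-dien-1-one, aryl cis to the ketene carbon | CC(C)=CCC/C(C)=C/CC(Cc1c(C)c(OC)cc(/C=C(O[Si](C(C)C)(C(C)C)C(C)C)\C=C=O)c1OC)=C(C)C | intermediate (not isolated)
23 | 8a-H cyclohexadienone tautomer of 24 (C8 ketone, racemic) | CC(C)=CCC/C(C)=C/CC(CC1=C(OC)C2=CC(O[Si](C(C)C)(C(C)C)C(C)C)=CC(=O)C2C(OC)=C1C)=C(C)C | intermediate (not isolated)
24 | 1,4-dimethoxy-2-methyl-3-R-6-(triisopropylsilyloxy)naphthalen-8-ol (= 5,8-dimethoxy-7-methyl-6-R-3-(triisopropylsilyloxy)naphthalen-1-ol) | CC(C)=CCC/C(C)=C/CC(Cc1c(C)c(OC)c2c(O)cc(O[Si](C(C)C)(C(C)C)C(C)C)cc2c1OC)=C(C)C | intermediate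
25 | 1,4-dimethoxy-2-methyl-3-R-6,8-bis(triisopropylsilyloxy)naphthalene | CC(C)=CCC/C(C)=C/CC(Cc1c(C)c(OC)c2c(O[Si](C(C)C)(C(C)C)C(C)C)cc(O[Si](C(C)C)(C(C)C)C(C)C)cc2c1OC)=C(C)C | intermediate
26 | 2-methyl-3-R-6,8-bis(triisopropylsilyloxy)naphthalene-1,4-dione | CC(C)=CCC/C(C)=C/CC(CC1=C(C)C(=O)c2c(O[Si](C(C)C)(C(C)C)C(C)C)cc(O[Si](C(C)C)(C(C)C)C(C)C)cc2C1=O)=C(C)C | intermediate
27 | (2S,3R)-2,3-epoxy-2-methyl-3-R-6,8-bis(triisopropylsilyloxy)-2,3-dihydronaphthalene-1,4-dione | CC(C)=CCC/C(C)=C/CC(C[C@@]12O[C@]1(C)C(=O)c1c(O[Si](C(C)C)(C(C)C)C(C)C)cc(O[Si](C(C)C)(C(C)C)C(C)C)cc1C2=O)=C(C)C | intermediate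
28 | (2S,3R)-2,3-epoxy-6,8-dihydroxy-2-methyl-3-R-2,3-dihydronaphthalene-1,4-dione | CC(C)=CCC/C(C)=C/CC(C[C@@]12O[C@]1(C)C(=O)c1c(O)cc(O)cc1C2=O)=C(C)C | intermediate
29 | (2R,3S)-2-chloro-3,6,8-trihydroxy-2-methyl-3-R-2,3-dihydronaphthalene-1,4-dione | CC(C)=CCC/C(C)=C/CC(C[C@]1(O)C(=O)c2cc(O)cc(O)c2C(=O)[C@]1(C)Cl)=C(C)C | target

**Totals**
Total step count: 17.
Longest linear sequence: 13 steps (8 to 29 through steps 5–17; the branch from 1 and 2 is equally long, steps 1–4 and 9–17).

**Steps most likely to fail**

Step 12 (key step). After loss of nitrogen the excited diazoketone or a free acyl carbene may be intercepted before the aryl shift, for example by insertion into a C–H bond of the neighbouring methoxy group. The side-chain alkenes may also isomerise, or the product may screen the light, so that little arylketene reaches the alkyne. The fallback makes the same arylketene without light and without a carbene, and sets out from aldehyde 15. Wittig reaction with Ph3P=CHOMe (from methoxymethyltriphenylphosphonium chloride and KOtBu) gives the enol ether F1. Brief hydrolysis with dilute aqueous HCl in THF gives the arylacetaldehyde F2, Pinnick oxidation gives the arylacetic acid F3, and 1-chloro-N,N,2-trimethylprop-1-en-1-amine gives the arylacetyl chloride F4. Slow addition of Et3N to F4 and excess 19 in toluene at 80 °C dehydrochlorinates F4 to ketene 20. This then runs thermally through 21, 22 and 23 (the classical arylketene–ynol ether naphthol synthesis) and comes back to the route at naphthol 24.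

Step 15. Facial discrimination may be poor on a tetrasubstituted quinone double bond, since this catalyst class is established mainly for 2-monosubstituted naphthoquinones. The peri silyl ether may also be lost under aqueous base. The fallback replaces asymmetric catalysis by resolution and sets out from quinone 26. Epoxidation without chiral control (t-BuOOH, DBU, CH2Cl2, 0 °C, anhydrous so the silyl ethers are not at risk) gives the racemic epoxide F5. Preparative chromatography on a chiral stationary phase (amylose tris(3,5-dimethylphenylcarbamate)) separates 27 from its mirror image, the (2R,3S)-epoxide F6. The route resumes at 27, and the absolute configuration is assigned by carrying each enantiomer through to 29 and comparing chiroptical data.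

Step 17. Chloride may attack C3 instead of C2, since both oxirane carbons are quaternary and α to a carbonyl, or the opening may be too slow under conditions mild enough for the side-chain alkenes. The fallback removes the competing carbonyl for the duration of the opening and sets out from bis-silyl epoxide 27. Reduction with NaBH4 and CeCl3·7H2O (MeOH/THF, −78 °C) should take the unhindered, non-donor-conjugated C4 ketone to the C4 carbinol F7 (C4 epimers not separated). In F7, C2 is at once α to the only remaining ketone and the distal carbon of a 2,3-epoxy alcohol, so Ti(OiPr)4-assisted opening with NH4Cl in THF should deliver chloride to C2 with inversion and give the chloro diol F8. Dess–Martin periodinane oxidises the secondary C4 alcohol back to the ketone, giving the bis-silyl chlorohydrin F9. Bu4NF buffered with AcOH removes both silyl groups, and the sequence comes back to the route at target 29.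

**Further compounds**
F1 | step 12 | 1-(2-methoxyethenyl)-3-R-2,5-dimethoxy-4-methylbenzene (E/Z mixture) | CC(C)=CCC/C(C)=C/CC(Cc1c(C)c(OC)cc(C=COC)c1OC)=C(C)C
F2 | step 12 | (3-R-2,5-dimethoxy-4-methylphenyl)acetaldehyde | CC(C)=CCC/C(C)=C/CC(Cc1c(C)c(OC)cc(CC=O)c1OC)=C(C)C
F3 | step 12 | (3-R-2,5-dimethoxy-4-methylphenyl)acetic acid | CC(C)=CCC/C(C)=C/CC(Cc1c(C)c(OC)cc(CC(=O)O)c1OC)=C(C)C
F4 | step 12 | (3-R-2,5-dimethoxy-4-methylphenyl)acetyl chloride | CC(C)=CCC/C(C)=C/CC(Cc1c(C)c(OC)cc(CC(=O)Cl)c1OC)=C(C)C
F5 | step 15 | racemic 2,3-epoxy-2-methyl-3-R-6,8-bis(triisopropylsilyloxy)-2,3-dihydronaphthalene-1,4-dione | CC(C)=CCC/C(C)=C/CC(CC12OC1(C)C(=O)c1c(O[Si](C(C)C)(C(C)C)C(C)C)cc(O[Si](C(C)C)(C(C)C)C(C)C)cc1C2=O)=C(C)C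
F6 | step 15 | (2R,3S)-2,3-epoxy-2-methyl-3-R-6,8-bis(triisopropylsilyloxy)-2,3-dihydronaphthalene-1,4-dione (enantiomer of 27) | CC(C)=CCC/C(C)=C/CC(C[C@]12O[C@@]1(C)C(=O)c1c(O[Si](C(C)C)(C(C)C)C(C)C)cc(O[Si](C(C)C)(C(C)C)C(C)C)cc1C2=O)=C(C)C
F7 | step 17 | C4 carbinol of epoxide 27 (oxirane configuration as in 27; C4 epimers not separated) | CC(C)=CCC/C(C)=C/CC(C[C@@]12O[C@]1(C)C(=O)c1c(O[Si](C(C)C)(C(C)C)C(C)C)cc(O[Si](C(C)C)(C(C)C)C(C)C)cc1C2O)=C(C)C
F8 | step 17 | (2R,3S)-2-chloro-3,4-dihydroxy-2-methyl-3-R-6,8-bis(triisopropylsilyloxy)-3,4-dihydronaphthalen-1(2H)-one (C4 epimers) | CC(C)=CCC/C(C)=C/CC(C[C@]1(O)C(O)c2cc(O[Si](C(C)C)(C(C)C)C(C)C)cc(O[Si](C(C)C)(C(C)C)C(C)C)c2C(=O)[C@]1(C)Cl)=C(C)C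
F9 | step 17 | (2R,3S)-2-chloro-3-hydroxy-2-methyl-3-R-6,8-bis(triisopropylsilyloxy)-2,3-dihydronaphthalene-1,4-dione | CC(C)=CCC/C(C)=C/CC(C[C@]1(O)C(=O)c2cc(O[Si](C(C)C)(C(C)C)C(C)C)cc(O[Si](C(C)C)(C(C)C)C(C)C)c2C(=O)[C@]1(C)Cl)=C(C)C
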